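**Retrosynthetic overview** (ring numbering: O1, C2 quaternary, C3 oxygen-bearing, C4, C5, C6 alkylidene, C7)
1. Target 31 ⇐ silyl-protected diacetate 30 ⇐ diol 29 ⇐ (3R)-alcohol 28 ⇐ oxepan-3-one 27 (reagent-controlled ketone reduction, then desilylation and acetylation).
2. Key disconnection C3–C4: 27 ⇐ acyclic dienyl thioester 25, by one-pot anti-Markovnikov hydroboration of a vinyl group and ring-closing acyl cross-coupling. The oxepane is the only ring and is formed last.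
3. Enabling feature: C4–C5 are a saturated two-carbon arm on the alkylidene carbon C6, so they can be stored as a vinyl group (1,3-diene C4=C5–C6=C). C3 sits next to the hydrogen-free C2, so it can be stored as a non-enolisable acyl group.
4. The (E)-alkene at C6 is fixed before ring closure by hydroxyl-directed hydroalumination/iodination of a but-2-yn-1-ol ether and Stille vinylation. C2 comes from (R)-2-methylglycidol by copper-catalysed Grignard opening.
5. The side-chain pair C4'/C5' comes from a Brown (Z)-crotylboration of 4-methylpent-3-enal.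

Key step: step 16

Remark: 4-methylpent-3-en-1-ol, (R)-2-methylglycidol and (−)-B-methoxydiisopinocampheylborane are taken as purchasable. TBS = tert-butyldimethylsilyl, PMB = 4-methoxybenzyl, 9-BBN-H = 9-borabicyclo[3.3.1]nonane, Ipc = isopinocampheyl, dba = dibenzylideneacetone, DMAP = 4-(dimethylamino)pyridine.

Step 1
Reactants: 1 4-methylpent-3-en-1-ol
Product: 2 4-methylpent-3-enal
Conditions: Dess–Martin periodinane, pyridine, CH2Cl2, 0 °C; used at once as a cold solution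
Reagents that add atoms: none
Why: Dess–Martin oxidation under buffered, non-basic conditions should give the β,γ-unsaturated aldehyde without moving the trisubstituted alkene into conjugation.

Step 2
Reactants: 2 4-methylpent-3-enal
Product: 4 (3R,4R)-3,7-dimethylocta-1,6-dien-4-ol, via diisopinocampheylborinate ester 3 (not isolated)
Conditions: cis-2-butene, KOt-Bu, n-BuLi, THF, −78 to −45 °C; (−)-Ipc2BOMe, −78 °C; BF3·OEt2; then 2, −78 °C; NaOH, H2O2, 0 °C to rt
Reagents that add atoms: cis-2-butene (C/C=C\C); (−)-B-methoxydiisopinocampheylborane (COB([C@@H]1C[C@@H]2C[C@H]([C@H]1C)C2(C)C)[C@@H]1C[C@@H]2C[C@H]([C@H]1C)C2(C)C)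
Why: Brown crotylboration: the (Z)-crotylborane adds through a closed chair (Zimmerman–Traxler) transition state, so the Z geometry gives the syn methyl/hydroxyl pair, and the isopinocampheyl groups derived from (+)-α-pinene direct attack to the Si face of the aldehyde, which should set C3 and C4 as R, while the boron unit of the reagent stays only in borinate 3 and is removed in the oxidative work-up.

Step 3
Reactants: 4 (3R,4R)-3,7-dimethylocta-1,6-dien-4-ol
Product: 5 (3R,4R)-4-(TBS-oxy)-3,7-dimethylocta-1,6-diene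
Conditions: TBSOTf, 2,6-lutidine, CH2Cl2, −78 to 0 °C
Reagents that add atoms: tert-butyldimethylsilyl triflate (CC(C)(C)[Si](C)(C)OS(=O)(=O)C(F)(F)F)
Why: Silylation of the secondary alcohol with the reactive silyl triflate protects the C5' oxygen for the whole route and touches no stereocentre.

Step 4
Reactants: 5 (3R,4R)-4-(TBS-oxy)-3,7-dimethylocta-1,6-diene
Product: 7 (3R,4R)-4-(TBS-oxy)-3,7-dimethyloct-6-en-1-ol, via B-alkyl-9-BBN borane 6 (not isolated)
Conditions: 9-BBN-H, THF, 0 °C to rt; then NaOH, H2O2, 0 °C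
Reagents that add atoms: 9-BBN-H (B1C2CCCC1CCC2); hydrogen peroxide (OO)
Why: Hydroboration–oxidation: the bulky borane adds only to the monosubstituted alkene with boron on the terminal carbon (boron stays only in borane 6) and leaves the trisubstituted alkene, and oxidation with retention gives the primary alcohol.

Step 5
Reactants: 7 (3R,4R)-4-(TBS-oxy)-3,7-dimethyloct-6-en-1-ol
Product: 8 (3R,4R)-1-bromo-4-(TBS-oxy)-3,7-dimethyloct-6-ene
Conditions: CBr4, PPh3, CH2Cl2, 0 °C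
Reagents that add atoms: carbon tetrabromide (BrC(Br)(Br)Br)
Why: Appel bromination converts the primary alcohol into the bromide by SN2 at CH2 under neutral conditions that spare the silyl ether and the alkene.

Step 6
Reactants: 9 (R)-2-methylglycidol
Product: 11 (2S)-2-[(PMB-oxy)methyl]-2-methyloxirane, via sodium alkoxide 10 (not isolated)
Conditions: NaH, PMBCl, Bu4NI (cat.), THF/DMF, 0 °C to rt
Reagents that add atoms: sodium hydride ([Na+].[H-]); 4-methoxybenzyl chloride (COc1ccc(CCl)cc1)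
Why: Williamson etherification of the primary alkoxide (sodium stays only in alkoxide 10) leaves the quaternary epoxide carbon untouched, and the descriptor changes from R to S only because the CIP priorities change.

Step 7
Reactants: 8 (3R,4R)-1-bromo-4-(TBS-oxy)-3,7-dimethyloct-6-ene; 11 (2S)-2-[(PMB-oxy)methyl]-2-methyloxirane
Product: 13 (2S,6R,7R)-7-(TBS-oxy)-1-(PMB-oxy)-2,6,10-trimethylundec-9-en-2-ol, via Grignard reagent 12 (not isolated)
Conditions: Mg, THF, rt to 40 °C; then CuI (10 mol%), 11, THF, −30 to 0 °C; aq. NH4Cl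
Reagents that add atoms: magnesium ([Mg])
Why: Copper-catalysed SN2 opening of the 2,2-disubstituted epoxide at its unsubstituted CH2 by the primary Grignard reagent (magnesium stays only in 12) joins the two fragments without touching the quaternary carbinol carbon, so C2 keeps the configuration of the glycidol.

Step 8
Reactants: 13 (2S,6R,7R)-7-(TBS-oxy)-1-(PMB-oxy)-2,6,10-trimethylundec-9-en-2-ol
Product: 15 (2S,6R,7R)-7-(TBS-oxy)-1-(PMB-oxy)-2,6,10-trimethyl-2-(prop-2-yn-1-yloxy)undec-9-ene, via sodium alkoxide 14 (not isolated)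
Conditions: NaH, propargyl bromide, Bu4NI (cat.), DMF, 0 °C to rt
Reagents that add atoms: sodium hydride ([Na+].[H-]); propargyl bromide (C#CCBr)
Why: Williamson O-alkylation of the tertiary alkoxide (sodium stays only in alkoxide 14) with the reactive, unhindered propargylic bromide installs C7 and the two alkyne carbons that become C6 and the exocyclic carbon.

Step 9
Reactants: 15 (2S,6R,7R)-7-(TBS-oxy)-1-(PMB-oxy)-2,6,10-trimethyl-2-(prop-2-yn-1-yloxy)undec-9-ene
Product: 17 4-{[(2S,6R,7R)-7-(TBS-oxy)-1-(PMB-oxy)-2,6,10-trimethylundec-9-en-2-yl]oxy}but-2-yn-1-ol, via lithium acetylide 16 (not isolated)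
Conditions: n-BuLi, THF, −78 °C; (CH2O)n, −78 °C to rt; aq. NH4Cl
Reagents that add atoms: n-butyllithium ([Li]CCCC); formaldehyde as paraformaldehyde (C=O)
Why: Deprotonation of the terminal alkyne (lithium stays only in acetylide 16) and addition of the acetylide to formaldehyde gives the propargylic alcohol that directs the next step.

Step 10
Reactants: 17 4-{[(2S,6R,7R)-7-(TBS-oxy)-1-(PMB-oxy)-2,6,10-trimethylundec-9-en-2-yl]oxy}but-2-yn-1-ol
Product: 19 (2Z)-4-{[(2S,6R,7R)-7-(TBS-oxy)-1-(PMB-oxy)-2,6,10-trimethylundec-9-en-2-yl]oxy}-3-iodobut-2-en-1-ol, via sodium vinylalanate 18 (not isolated)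
Conditions: NaAlH2(OCH2CH2OCH3)2, THF, 0 °C; then I2, THF, −78 to 0 °C
Reagents that add atoms: sodium bis(2-methoxyethoxy)aluminium dihydride ([Na+].COCCO[AlH2-]OCCOC); iodine (II)
Why: Hydroxyl-directed trans-hydroalumination delivers hydride to the alkyne carbon next to CH2OH and places aluminium on the distal carbon in the five-membered alkoxy-aluminate 18 (the only compound that keeps the aluminate unit), and iodinolysis with retention at low temperature should give only the (Z)-3-iodo allylic alcohol, which fixes the geometry of the later exocyclic alkene.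

Step 11
Reactants: 19 (2Z)-4-{[(2S,6R,7R)-7-(TBS-oxy)-1-(PMB-oxy)-2,6,10-trimethylundec-9-en-2-yl]oxy}-3-iodobut-2-en-1-ol
Product: 20 (2S,6R,7R)-7-(TBS-oxy)-2-{[(2Z)-4-(TBS-oxy)-2-iodobut-2-en-1-yl]oxy}-1-(PMB-oxy)-2,6,10-trimethylundec-9-ene
Conditions: TBSCl, imidazole, DMF, rt
Reagents that add atoms: tert-butyldimethylsilyl chloride (CC(C)(C)[Si](C)(C)Cl)
Why: Silylation of the primary allylic alcohol gives an ether that cannot ionise under the later palladium steps, as an allylic ester would.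

Step 12
Reactants: 20 (2S,6R,7R)-7-(TBS-oxy)-2-{[(2Z)-4-(TBS-oxy)-2-iodobut-2-en-1-yl]oxy}-1-(PMB-oxy)-2,6,10-trimethylundec-9-ene
Product: 21 (2S,6R,7R)-7-(TBS-oxy)-2-{[(2Z)-4-(TBS-oxy)-2-iodobut-2-en-1-yl]oxy}-2,6,10-trimethylundec-9-en-1-ol
Conditions: DDQ (2,3-dichloro-5,6-dicyano-1,4-benzoquinone), CH2Cl2/pH 7 buffer, 0 °C
Reagents that add atoms: none
Why: Oxidative cleavage of the electron-rich benzyl ether by DDQ frees the C3 alcohol while silyl ethers, alkenyl iodide and alkene survive, and it is done before the diene is present.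

Step 13
Reactants: 21 (2S,6R,7R)-7-(TBS-oxy)-2-{[(2Z)-4-(TBS-oxy)-2-iodobut-2-en-1-yl]oxy}-2,6,10-trimethylundec-9-en-1-ol
Product: 22 (2S,6R,7R)-7-(TBS-oxy)-2-{[(2E)-4-(TBS-oxy)-2-ethenylbut-2-en-1-yl]oxy}-2,6,10-trimethylundec-9-en-1-ol
Conditions: tributyl(vinyl)stannane, Pd(PPh3)4 (5 mol%), DMF, 50 °C
Reagents that add atoms: tributyl(vinyl)stannane (C=C[Sn](CCCC)(CCCC)CCCC)
Why: Stille coupling proceeds with retention at the alkenyl iodide, so the vinyl group (future C5 and C4) takes the place of iodine cis to CH2OTBS and the (E)-1,3-diene results.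

Step 14
Reactants: 22 (2S,6R,7R)-7-(TBS-oxy)-2-{[(2E)-4-(TBS-oxy)-2-ethenylbut-2-en-1-yl]oxy}-2,6,10-trimethylundec-9-en-1-ol
Product: 24 (2S,6R,7R)-7-(TBS-oxy)-2-{[(2E)-4-(TBS-oxy)-2-ethenylbut-2-en-1-yl]oxy}-2,6,10-trimethylundec-9-enoic acid, via aldehyde 23 (not isolated)
Conditions: TEMPO (2,2,6,6-tetramethylpiperidin-1-oxyl, C9H18NO, 20 mol%), PhI(OAc)2, MeCN/H2O, rt
Reagents that add atoms: water (O)
Why: Oxoammonium oxidation takes the primary alcohol to the aldehyde and its hydrate on to the acid, and C2 has no hydrogen, so nothing can epimerise.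

Step 15
Reactants: 24 (2S,6R,7R)-7-(TBS-oxy)-2-{[(2E)-4-(TBS-oxy)-2-ethenylbut-2-en-1-yl]oxy}-2,6,10-trimethylundec-9-enoic acid
Product: 25 S-phenyl (2S,6R,7R)-7-(TBS-oxy)-2-{[(2E)-4-(TBS-oxy)-2-ethenylbut-2-en-1-yl]oxy}-2,6,10-trimethylundec-9-enethioate
Conditions: PhSH, DCC (N,N'-dicyclohexylcarbodiimide), DMAP (cat.), CH2Cl2, 0 °C to rt
Reagents that add atoms: thiophenol (Sc1ccccc1)
Why: Steglich thioesterification turns the hindered acid into the aryl thioester that serves as the acyl electrophile of the key step.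

Step 16
Reactants: 25 S-phenyl (2S,6R,7R)-7-(TBS-oxy)-2-{[(2E)-4-(TBS-oxy)-2-ethenylbut-2-en-1-yl]oxy}-2,6,10-trimethylundec-9-enethioate
Product: 27 (2S,6E)-6-[2-(TBS-oxy)ethylidene]-2-[(4R,5R)-5-(TBS-oxy)-4,8-dimethylnon-7-en-1-yl]-2-methyloxepan-3-one, via B-alkyl-9-BBN borane 26 (not isolated)
Conditions: 9-BBN-H (1.05 equiv), THF, 0 °C to rt; then slow addition to Pd2(dba)3 (5 mol%), P(2-furyl)3 (20 mol%), Cu(O2C-2-C4H3S) (copper thiophene-2-carboxylate, 1.5 equiv), Cs2CO3, THF, 50 °C, about 2 mM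
Reagents that add atoms: 9-BBN-H (B1C2CCCC1CCC2)
Why: Proposed new method: 9-BBN-H should add anti-Markovnikov to the only monosubstituted alkene (the vinyl group on C6) and put boron on C4 (boron stays only in borane 26); zerovalent palladium then inserts into the C(acyl)–S bond at C3, the copper carboxylate takes up the thiolate and passes its carboxylate to boron, the primary C4 alkyl group moves to palladium, and reductive elimination forms C3–C4. The closest known reaction type is the Liebeskind–Srogl ketone synthesis from thioesters and B-alkyl-9-BBN reagents, combined with the hydroboration/ring-closing logic of B-alkyl Suzuki–Miyaura cyclisations; the new element is the ring-closing, seven-membered variant on an α-quaternary thioester. The oxepane closes in a 7-exo-trig sense at the acyl carbon, by reductive elimination from an eight-membered acyl(alkyl)palladacycle, helped by the fully substituted C2 and the rigid alkene spacer. No stereocentre is created: C2 has no α-hydrogen and cannot epimerise, and the (E)-alkene at C6 does not take part. The step needs chemoselective hydroboration (secured by the steric demand of 9-BBN-H, which spares both trisubstituted alkenes and the thioester), cyclisation over oligomerisation (slow addition at high dilution) and ketone formation over decarbonylation or β-hydride loss (mild neutral activation; CO loss would need a tertiary alkylpalladium, and acyl–alkyl reductive elimination is fast).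

Step 17
Reactants: 27 (2S,6E)-6-[2-(TBS-oxy)ethylidene]-2-[(4R,5R)-5-(TBS-oxy)-4,8-dimethylnon-7-en-1-yl]-2-methyloxepan-3-one
Product: 28 (2S,3R,6E)-6-[2-(TBS-oxy)ethylidene]-2-[(4R,5R)-5-(TBS-oxy)-4,8-dimethylnon-7-en-1-yl]-2-methyloxepan-3-ol
Conditions: (S)-2-methyl-CBS-oxazaborolidine [(3aS)-1-methyl-3,3-diphenyltetrahydro-1H,3H-pyrrolo[1,2-c][1,3,2]oxazaborole, C18H20BNO, 30 mol%], catecholborane, toluene, −78 °C; MeOH, then aq. NaOH wash
Reagents that add atoms: none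
Why: Corey–Bakshi–Shibata reduction: the (S)-oxazaborolidine should bind the ketone with the fully substituted C2 as the large group and C4H2 as the small one and deliver hydride to the face that gives the (3R)-alcohol (reagent control over the weak methyl-versus-chain bias at C2), while catecholborane at −78 °C leaves the trisubstituted alkenes alone.

Step 18
Reactants: 28 (2S,3R,6E)-6-[2-(TBS-oxy)ethylidene]-2-[(4R,5R)-5-(TBS-oxy)-4,8-dimethylnon-7-en-1-yl]-2-methyloxepan-3-ol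
Product: 29 (2S,3R,6E)-6-(2-hydroxyethylidene)-2-[(4R,5R)-5-(TBS-oxy)-4,8-dimethylnon-7-en-1-yl]-2-methyloxepan-3-ol
Conditions: HF·pyridine, pyridine, THF, 0 °C
Reagents that add atoms: none
Why: Buffered fluoride cleaves the unhindered primary allylic silyl ether much faster than the secondary one flanked by the methyl-bearing carbon, so only the C5' oxygen stays protected.

Step 19
Reactants: 29 (2S,3R,6E)-6-(2-hydroxyethylidene)-2-[(4R,5R)-5-(TBS-oxy)-4,8-dimethylnon-7-en-1-yl]-2-methyloxepan-3-ol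
Product: 30 (2S,3R,6E)-6-(2-acetoxyethylidene)-2-[(4R,5R)-5-(TBS-oxy)-4,8-dimethylnon-7-en-1-yl]-2-methyloxepan-3-yl acetate
Conditions: Ac2O, pyridine, DMAP (cat.), CH2Cl2, rt
Reagents that add atoms: acetic anhydride (CC(=O)OC(C)=O)
Why: DMAP-catalysed acylation should esterify both the primary allylic and the hindered ring hydroxyl with retention at C3.

Step 20
Reactants: 30 (2S,3R,6E)-6-(2-acetoxyethylidene)-2-[(4R,5R)-5-(TBS-oxy)-4,8-dimethylnon-7-en-1-yl]-2-methyloxepan-3-yl acetate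
Product: 31 (2S,3R,6E)-6-(2-acetoxyethylidene)-2-[(4R,5R)-5-hydroxy-4,8-dimethylnon-7-en-1-yl]-2-methyloxepan-3-yl acetate
Conditions: aq. HF, MeCN, 0 °C to rt
Reagents that add atoms: none
Why: Acidic fluoride removes the last silyl ether under conditions that leave both acetates in place, and the freed hydroxyl is too remote for acyl migration.

**Compound list**
1 | 4-methylpent-3-en-1-ol | CC(C)=CCCO | starting material
2 | 4-methylpent-3-enal | CC(C)=CCC=O | intermediate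
3 | (3R,4R)-3,7-dimethylocta-1,6-dien-4-yl diisopinocampheylborinate | C=C[C@@H](C)[C@H](OB([C@@H]1C[C@@H]2C[C@H]([C@H]1C)C2(C)C)[C@@H]1C[C@@H]2C[C@H]([C@H]1C)C2(C)C)CC=C(C)C | intermediate (not isolated)
4 | (3R,4R)-3,7-dimethylocta-1,6-dien-4-ol | C=C[C@@H](C)[C@H](O)CC=C(C)C | intermediate
5 | (3R,4R)-4-(TBS-oxy)-3,7-dimethylocta-1,6-diene | C=C[C@@H](C)[C@H](O[Si](C)(C)C(C)(C)C)CC=C(C)C | intermediate
6 | 9-[(3R,4R)-4-(TBS-oxy)-3,7-dimethyloct-6-en-1-yl]-9-borabicyclo[3.3.1]nonane | B1(CC[C@@H](C)[C@H](O[Si](C)(C)C(C)(C)C)CC=C(C)C)C2CCCC1CCC2 | intermediate (not isolated)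
7 | (3R,4R)-4-(TBS-oxy)-3,7-dimethyloct-6-en-1-ol | OCC[C@@H](C)[C@H](O[Si](C)(C)C(C)(C)C)CC=C(C)C | intermediate
8 | (3R,4R)-1-bromo-4-(TBS-oxy)-3,7-dimethyloct-6-ene | BrCC[C@@H](C)[C@H](O[Si](C)(C)C(C)(C)C)CC=C(C)C | intermediate
9 | (R)-2-methylglycidol [(2R)-2-methyloxiran-2-yl]methanol | OC[C@@]1(C)OC1 | starting material
10 | sodium [(2R)-2-methyloxiran-2-yl]methanolate | [Na+].[O-]C[C@@]1(C)OC1 | intermediate (not isolated)
11 | (2S)-2-[(PMB-oxy)methyl]-2-methyloxirane | COc1ccc(COC[C@@]2(C)OC2)cc1 | intermediate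
12 | [(3R,4R)-4-(TBS-oxy)-3,7-dimethyloct-6-en-1-yl]magnesium bromide | Br[Mg]CC[C@@H](C)[C@H](O[Si](C)(C)C(C)(C)C)CC=C(C)C | intermediate (not isolated)
13 | (2S,6R,7R)-7-(TBS-oxy)-1-(PMB-oxy)-2,6,10-trimethylundec-9-en-2-ol | COc1ccc(COC[C@@](C)(O)CCC[C@@H](C)[C@H](O[Si](C)(C)C(C)(C)C)CC=C(C)C)cc1 | intermediate
14 | sodium (2S,6R,7R)-7-(TBS-oxy)-1-(PMB-oxy)-2,6,10-trimethylundec-9-en-2-olate | [Na+].COc1ccc(COC[C@@](C)([O-])CCC[C@@H](C)[C@H](O[Si](C)(C)C(C)(C)C)CC=C(C)C)cc1 | intermediate (not isolated)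
15 | (2S,6R,7R)-7-(TBS-oxy)-1-(PMB-oxy)-2,6,10-trimethyl-2-(prop-2-yn-1-yloxy)undec-9-ene | COc1ccc(COC[C@@](C)(OCC#C)CCC[C@@H](C)[C@H](O[Si](C)(C)C(C)(C)C)CC=C(C)C)cc1 | intermediate
16 | lithium acetylide of 15 | COc1ccc(COC[C@@](C)(OCC#C[Li])CCC[C@@H](C)[C@H](O[Si](C)(C)C(C)(C)C)CC=C(C)C)cc1 | intermediate (not isolated)
17 | 4-{[(2S,6R,7R)-7-(TBS-oxy)-1-(PMB-oxy)-2,6,10-trimethylundec-9-en-2-yl]oxy}but-2-yn-1-ol | COc1ccc(COC[C@@](C)(OCC#CCO)CCC[C@@H](C)[C@H](O[Si](C)(C)C(C)(C)C)CC=C(C)C)cc1 | intermediate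
18 | sodium vinylalanate of 17 (five-membered oxa-aluminacycle with aluminium on the carbon that becomes C6) | COc1ccc(COC[C@@](C)(OCC2=CCO[Al-]2(OCCOC)OCCOC)CCC[C@@H](C)[C@H](O[Si](C)(C)C(C)(C)C)CC=C(C)C)cc1.[Na+] | intermediate (not isolated)
19 | (2Z)-4-{[(2S,6R,7R)-7-(TBS-oxy)-1-(PMB-oxy)-2,6,10-trimethylundec-9-en-2-yl]oxy}-3-iodobut-2-en-1-ol | COc1ccc(COC[C@@](C)(OC/C(I)=C/CO)CCC[C@@H](C)[C@H](O[Si](C)(C)C(C)(C)C)CC=C(C)C)cc1 | intermediate
20 | (2S,6R,7R)-7-(TBS-oxy)-2-{[(2Z)-4-(TBS-oxy)-2-iodobut-2-en-1-yl]oxy}-1-(PMB-oxy)-2,6,10-trimethylundec-9-ene | COc1ccc(COC[C@@](C)(OC/C(I)=C/CO[Si](C)(C)C(C)(C)C)CCC[C@@H](C)[C@H](O[Si](C)(C)C(C)(C)C)CC=C(C)C)cc1 | intermediate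
21 | (2S,6R,7R)-7-(TBS-oxy)-2-{[(2Z)-4-(TBS-oxy)-2-iodobut-2-en-1-yl]oxy}-2,6,10-trimethylundec-9-en-1-ol | OC[C@@](C)(OC/C(I)=C/CO[Si](C)(C)C(C)(C)C)CCC[C@@H](C)[C@H](O[Si](C)(C)C(C)(C)C)CC=C(C)C | intermediate
22 | (2S,6R,7R)-7-(TBS-oxy)-2-{[(2E)-4-(TBS-oxy)-2-ethenylbut-2-en-1-yl]oxy}-2,6,10-trimethylundec-9-en-1-ol | OC[C@@](C)(OC/C(C=C)=C/CO[Si](C)(C)C(C)(C)C)CCC[C@@H](C)[C@H](O[Si](C)(C)C(C)(C)C)CC=C(C)C | intermediate
23 | (2S,6R,7R)-7-(TBS-oxy)-2-{[(2E)-4-(TBS-oxy)-2-ethenylbut-2-en-1-yl]oxy}-2,6,10-trimethylundec-9-enal | O=C[C@@](C)(OC/C(C=C)=C/CO[Si](C)(C)C(C)(C)C)CCC[C@@H](C)[C@H](O[Si](C)(C)C(C)(C)C)CC=C(C)C | intermediate (not isolated)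
24 | (2S,6R,7R)-7-(TBS-oxy)-2-{[(2E)-4-(TBS-oxy)-2-ethenylbut-2-en-1-yl]oxy}-2,6,10-trimethylundec-9-enoic acid | OC(=O)[C@@](C)(OC/C(C=C)=C/CO[Si](C)(C)C(C)(C)C)CCC[C@@H](C)[C@H](O[Si](C)(C)C(C)(C)C)CC=C(C)C | intermediate
25 | S-phenyl (2S,6R,7R)-7-(TBS-oxy)-2-{[(2E)-4-(TBS-oxy)-2-ethenylbut-2-en-1-yl]oxy}-2,6,10-trimethylundec-9-enethioate | O=C(Sc1ccccc1)[C@@](C)(OC/C(C=C)=C/CO[Si](C)(C)C(C)(C)C)CCC[C@@H](C)[C@H](O[Si](C)(C)C(C)(C)C)CC=C(C)C | intermediate
26 | S-phenyl (2S,6R,7R)-2-({(2E)-2-[2-(9-borabicyclo[3.3.1]nonan-9-yl)ethyl]-4-(TBS-oxy)but-2-en-1-yl}oxy)-7-(TBS-oxy)-2,6,10-trimethylundec-9-enethioate | O=C(Sc1ccccc1)[C@@](C)(OC/C(CCB1C2CCCC1CCC2)=C/CO[Si](C)(C)C(C)(C)C)CCC[C@@H](C)[C@H](O[Si](C)(C)C(C)(C)C)CC=C(C)C | intermediate (not isolated)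
27 | (2S,6E)-6-[2-(TBS-oxy)ethylidene]-2-[(4R,5R)-5-(TBS-oxy)-4,8-dimethylnon-7-en-1-yl]-2-methyloxepan-3-one | CC(C)(C)[Si](C)(C)OC/C=C1\CCC(=O)[C@](C)(CCC[C@@H](C)[C@H](O[Si](C)(C)C(C)(C)C)CC=C(C)C)OC1 | intermediate
28 | (2S,3R,6E)-6-[2-(TBS-oxy)ethylidene]-2-[(4R,5R)-5-(TBS-oxy)-4,8-dimethylnon-7-en-1-yl]-2-methyloxepan-3-ol | CC(C)(C)[Si](C)(C)OC/C=C1\CC[C@@H](O)[C@](C)(CCC[C@@H](C)[C@H](O[Si](C)(C)C(C)(C)C)CC=C(C)C)OC1 | intermediate
29 | (2S,3R,6E)-6-(2-hydroxyethylidene)-2-[(4R,5R)-5-(TBS-oxy)-4,8-dimethylnon-7-en-1-yl]-2-methyloxepan-3-ol | OC/C=C1\CC[C@@H](O)[C@](C)(CCC[C@@H](C)[C@H](O[Si](C)(C)C(C)(C)C)CC=C(C)C)OC1 | intermediate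
30 | (2S,3R,6E)-6-(2-acetoxyethylidene)-2-[(4R,5R)-5-(TBS-oxy)-4,8-dimethylnon-7-en-1-yl]-2-methyloxepan-3-yl acetate | CC(=O)OC/C=C1\CC[C@@H](OC(C)=O)[C@](C)(CCC[C@@H](C)[C@H](O[Si](C)(C)C(C)(C)C)CC=C(C)C)OC1 | intermediate
31 | (2S,3R,6E)-6-(2-acetoxyethylidene)-2-[(4R,5R)-5-hydroxy-4,8-dimethylnon-7-en-1-yl]-2-methyloxepan-3-yl acetate | CC(=O)OC/C=C1\CC[C@@H](OC(C)=O)[C@](C)(CCC[C@@H](C)[C@H](O)CC=C(C)C)OC1 | target

**Step count**
Total: 20 steps. Longest linear sequence: 19 steps (steps 1–5 and 7–20); step 6 is a one-step branch.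

**Steps most likely to fail**

Step 16 (proposed new method). Transfer of the alkyl group from boron to the hindered acyl–palladium centre may be slow, so that intermolecular coupling, protodeboronation or loss of the thioester take over. The fallback uses known chemistry and sets out from acid 24. The acid would be condensed with N,O-dimethylhydroxylamine (EDC, DMAP) to the Weinreb amide F1. Hydroboration with 9-BBN-H would give the alkylborane F2, which would be oxidised (NaBO3) to the primary alcohol F3 and turned into the iodide F4 (I2, PPh3, imidazole). Treatment with t-BuLi at −78 °C would effect iodine–lithium exchange, and the alkyllithium F5 would close onto the amide through a chelated tetrahedral intermediate (anionic cyclisation onto a Weinreb amide). This comes back to the route at ketone 27.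

Step 17. Facial selectivity may be poor if the ring oxygen competes for the boron of the catalyst or if the ring conformation opposes the reagent. The fallback sets out from ketone 27: unselective reduction with NaBH4 in MeOH, separation of the C3 epimers by chromatography, and return of the unwanted (2S,3S)-alcohol F6 to 27 by Dess–Martin oxidation for another pass. It comes back to the route at 28.

Step 8. O-alkylation of the hindered tertiary alkoxide may stay incomplete, and the base may isomerise the propargyl ether to an allenyl ether. The fallback sets out from alcohol 13: its alkoxide 14 would be alkylated with the more reactive, non-isomerisable tert-butyl bromoacetate to the tert-butyl ester F7. Reduction with i-Bu2AlH at −78 °C would give the aldehyde F8, and Ohira–Bestmann homologation (dimethyl (1-diazo-2-oxopropyl)phosphonate, K2CO3, MeOH) would return to the route at alkyne 15.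

**Further compounds**
F1 | step 16 | (2S,6R,7R)-7-(TBS-oxy)-2-{[(2E)-4-(TBS-oxy)-2-ethenylbut-2-en-1-yl]oxy}-N-methoxy-N,2,6,10-tetramethylundec-9-enamide | CON(C)C(=O)[C@@](C)(OC/C(C=C)=C/CO[Si](C)(C)C(C)(C)C)CCC[C@@H](C)[C@H](O[Si](C)(C)C(C)(C)C)CC=C(C)C
F2 | step 16 | B-alkyl-9-BBN borane of F1 (boron on the terminal carbon of the former vinyl group) | CON(C)C(=O)[C@@](C)(OC/C(CCB1C2CCCC1CCC2)=C/CO[Si](C)(C)C(C)(C)C)CCC[C@@H](C)[C@H](O[Si](C)(C)C(C)(C)C)CC=C(C)C
F3 | step 16 | (2S,6R,7R)-7-(TBS-oxy)-2-{[(2E)-4-(TBS-oxy)-2-(2-hydroxyethyl)but-2-en-1-yl]oxy}-N-methoxy-N,2,6,10-tetramethylundec-9-enamide | CON(C)C(=O)[C@@](C)(OC/C(CCO)=C/CO[Si](C)(C)C(C)(C)C)CCC[C@@H](C)[C@H](O[Si](C)(C)C(C)(C)C)CC=C(C)C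
F4 | step 16 | (2S,6R,7R)-7-(TBS-oxy)-2-{[(2E)-4-(TBS-oxy)-2-(2-iodoethyl)but-2-en-1-yl]oxy}-N-methoxy-N,2,6,10-tetramethylundec-9-enamide | CON(C)C(=O)[C@@](C)(OC/C(CCI)=C/CO[Si](C)(C)C(C)(C)C)CCC[C@@H](C)[C@H](O[Si](C)(C)C(C)(C)C)CC=C(C)C
F5 | step 16 | alkyllithium from F4 (lithium in place of iodine) | CON(C)C(=O)[C@@](C)(OC/C(CC[Li])=C/CO[Si](C)(C)C(C)(C)C)CCC[C@@H](C)[C@H](O[Si](C)(C)C(C)(C)C)CC=C(C)C
F6 | step 17 | (2S,3S,6E)-6-[2-(TBS-oxy)ethylidene]-2-[(4R,5R)-5-(TBS-oxy)-4,8-dimethylnon-7-en-1-yl]-2-methyloxepan-3-ol | CC(C)(C)[Si](C)(C)OC/C=C1\CC[C@H](O)[C@](C)(CCC[C@@H](C)[C@H](O[Si](C)(C)C(C)(C)C)CC=C(C)C)OC1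
F7 | step 8 | tert-butyl 2-{[(2S,6R,7R)-7-(TBS-oxy)-1-(PMB-oxy)-2,6,10-trimethylundec-9-en-2-yl]oxy}acetate | COc1ccc(COC[C@@](C)(OCC(=O)OC(C)(C)C)CCC[C@@H](C)[C@H](O[Si](C)(C)C(C)(C)C)CC=C(C)C)cc1
F8 | step 8 | 2-{[(2S,6R,7R)-7-(TBS-oxy)-1-(PMB-oxy)-2,6,10-trimethylundec-9-en-2-yl]oxy}acetaldehyde | COc1ccc(COC[C@@](C)(OCC=O)CCC[C@@H](C)[C@H](O[Si](C)(C)C(C)(C)C)CC=C(C)C)cc1
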